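**Retrosynthetic overview**
1. Feature: in the single carbocycle (C1 CH–O-enoate, C2 C=O, C3 C–C7H2OH, C4 =CH, C5 CH–O-isobutyrate, C6 CH–iPr) the C2 carbonyl and the C5 oxygen stand 1,4 across C3=C4, the imprint of a base-opened 1,3-diene endoperoxide.
2. Late disconnections: both primary silyl ethers; the C1 ester (Yamaguchi acylation with silylated (E)-γ-hydroxytiglic acid, itself from a Wittig olefination); the C1–O bond (Rubottom oxidation anti to isopropyl); the C5 isobutyrate (Mitsunobu inversion).
3. Key disconnection: C2–O and C5–O to singlet oxygen and the (S)-diene C2=C3–C4=C5 that already carries C7 as a silyl ether; the resulting 2,3-dioxabicyclo[2.2.2]octene is opened by a Kornblum–DeLaMare rearrangement.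
4. The diene comes from (S)-4-isopropylcyclohex-2-enone through its kinetic dienyl triflate (carbonylation, reduction, silylation); the enone comes from 3-methylbutanal and methyl vinyl ketone by enamine-catalysed Michael addition and aldol condensation.
5. Ring order: carbocycle first (step 2), then the temporary 1,2-dioxane ring (step 7), cleaved in step 8; C6 is the only centre set by catalysis, and C2, C5 and C1 are relayed from it.

Key step: step 7

Remark: ring atoms keep the target numbering (C1–C6, C7 for the hydroxymethyl carbon) in every intermediate. The sense of induction in step 1 is assumed from the steric-shielding model of 2-(diarylmethyl)pyrrolidine enamines.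

**Route**

Step 1
Reactants: 1 3-methylbutanal; 2 methyl vinyl ketone
Product: 3 (S)-2-isopropyl-5-oxohexanal
Conditions: (S)-2-[methoxy(diphenyl)methyl]pyrrolidine (5 mol%), ethyl 3,4-dihydroxybenzoate (20 mol%), neat, 4 °C
Reagents that add atoms: none
Why: Enamine-catalysed Michael addition in which the E-enamine of 1 is shielded on one face by the diphenyl(methoxy)methyl group, so the enone adds to the open face and should set the future C6 centre as (S).

Step 2
Reactants: 3 (S)-2-isopropyl-5-oxohexanal
Product: 5 (S)-4-isopropylcyclohex-2-en-1-one, via β-hydroxy ketone 4 (not isolated)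
Conditions: KOH (0.1 M aq.), n-Bu4NOH (cat.), Et2O/THF/H2O, reflux, short reaction time
Reagents that add atoms: none
Why: Intramolecular aldol condensation (6-enolexo attack of the methyl ketone enolate on the aldehyde, then E1cB dehydration) closes the carbocycle; the brief biphasic base treatment should leave the α-branched centre intact.

Step 3
Reactants: 5 (S)-4-isopropylcyclohex-2-en-1-one
Product: 7 (S)-4-isopropylcyclohexa-1,5-dien-1-yl trifluoromethanesulfonate, via lithium dienolate 6 (not isolated)
Conditions: LiN(i-Pr)2, THF, −78 °C; then PhNTf2, −78 → 0 °C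
Reagents that add atoms: N-phenylbis(trifluoromethanesulfonimide), O=S(=O)(N(c1ccccc1)S(=O)(=O)C(F)(F)F)C(F)(F)F
Why: Kinetic α′-deprotonation of the enone gives the cross-conjugated dienolate, whose O-triflation fixes the C2=C3–C4=C5 diene; the γ-stereocentre is not touched.

Step 4
Reactants: 7 (S)-4-isopropylcyclohexa-1,5-dien-1-yl trifluoromethanesulfonate
Product: 8 methyl (S)-4-isopropylcyclohexa-1,5-diene-1-carboxylate
Conditions: Pd(OAc)2 (cat.), PPh3 (cat.), CO (1 atm), MeOH, Et3N, DMF, rt; crude ester used at once
Reagents that add atoms: carbon monoxide, [C-]#[O+]; methanol, CO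
Why: Palladium-catalysed alkoxycarbonylation of an enol triflate (oxidative addition to zerovalent palladium, CO insertion, methanolysis) installs C7 at room temperature without moving the diene.

Step 5
Reactants: 8 methyl (S)-4-isopropylcyclohexa-1,5-diene-1-carboxylate
Product: 9 [(S)-4-isopropylcyclohexa-1,5-dien-1-yl]methanol
Conditions: i-Bu2AlH (2.3 equiv), CH2Cl2, −78 → −20 °C
Reagents that add atoms: none
Why: 1,2-Reduction of the dienoate by the aluminium hydride gives the allylic alcohol and removes the acrylate that would make the diene electron-poor and prone to dimerise.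

Step 6
Reactants: 9 [(S)-4-isopropylcyclohexa-1,5-dien-1-yl]methanol
Product: 10 tert-butyl{[(S)-4-isopropylcyclohexa-1,5-dien-1-yl]methoxy}dimethylsilane (diene C2=C3–C4=C5, CH2OTBS on C3, isopropyl on C6)
Conditions: TBSCl, imidazole, DMF, 0 °C → rt
Reagents that add atoms: tert-butyldimethylsilyl chloride, CC(C)(C)[Si](C)(C)Cl
Why: Standard silylation of a primary allylic alcohol; the ether masks C7–OH through the Mitsunobu, enolisation and acylation steps.

Step 7
Reactants: 10 tert-butyl{[(S)-4-isopropylcyclohexa-1,5-dien-1-yl]methoxy}dimethylsilane; 11 dioxygen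
Product: 12 tert-butyl{[(1S,4R,7S)-7-isopropyl-2,3-dioxabicyclo[2.2.2]oct-5-en-5-yl]methoxy}dimethylsilane (peroxide bridge across C2 and C5, anti to the C6 isopropyl group)
Conditions: O2 (bubbling), 5,10,15,20-tetraphenylporphyrin (cat.), visible light, CH2Cl2, −40 °C
Reagents that add atoms: none
Why: Dye-sensitised singlet oxygen adds suprafacially in a concerted [4+2] cycloaddition to the ring-locked s-cis diene C2=C3–C4=C5, forming the C2–O and C5–O bonds together; the closest known reaction is the photooxygenation of cyclohexa-1,3-dienes of the α-phellandrene and α-terpinene type to endoperoxides. The 1,2-dioxane ring of the 2,3-dioxabicyclo[2.2.2]octene closes by this intermolecular cycloaddition, both of its new bonds being made in the same step and not by cyclisation of a tethered chain. The new centres C2 and C5 are necessarily cis to each other because the peroxide bridge spans one face, and their absolute sense is relayed from C6, whose isopropyl group should steer the oxygen to the opposite face. The step needs cycloaddition to win over the ene reaction, which the planar electron-rich cisoid diene secures, and anti facial selectivity, which need only be moderate because the syn adduct can be brought to the same isobutyrate 16 by retentive acylation. The low temperature limits ene hydroperoxidation, aromatisation and peroxide decomposition.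

Step 8
Reactants: 12 tert-butyl{[(1S,4R,7S)-7-isopropyl-2,3-dioxabicyclo[2.2.2]oct-5-en-5-yl]methoxy}dimethylsilane
Product: 13 (4S,5S)-2-{[(tert-butyldimethylsilyl)oxy]methyl}-4-hydroxy-5-isopropylcyclohex-2-en-1-one (C2 ketone, C5–OH anti to isopropyl)
Conditions: Et3N (0.5 equiv), CH2Cl2, 0 °C → rt
Reagents that add atoms: none
Why: Kornblum–DeLaMare rearrangement in which the amine removes the C2 bridgehead hydrogen as the O–O bond breaks, giving the C2 ketone conjugated with C3=C4 and leaving the C5–O bond and its configuration untouched; removal of C2–H should be preferred because C5–H lies next to the branched C6.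

Step 9
Reactants: 13 (4S,5S)-2-{[(tert-butyldimethylsilyl)oxy]methyl}-4-hydroxy-5-isopropylcyclohex-2-en-1-one; 14 isobutyric acid
Product: 16 (1R,6S)-3-{[(tert-butyldimethylsilyl)oxy]methyl}-6-isopropyl-4-oxocyclohex-2-en-1-yl 2-methylpropanoate (C5–O syn to isopropyl), via alkoxyphosphonium isobutyrate 15 (not isolated)
Conditions: PPh3, diisopropyl azodicarboxylate, toluene, 0 °C → rt
Reagents that add atoms: none
Why: Mitsunobu esterification, in which the carboxylate displaces the allylic oxyphosphonium group by SN2 with inversion at C5; E2 loss is disfavoured because the only C6 hydrogen is cis to the leaving group.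

Step 10
Reactants: 16 (1R,6S)-3-{[(tert-butyldimethylsilyl)oxy]methyl}-6-isopropyl-4-oxocyclohex-2-en-1-yl 2-methylpropanoate
Product: 18 (1R,6R)-3-{[(tert-butyldimethylsilyl)oxy]methyl}-6-isopropyl-4-[(trimethylsilyl)oxy]cyclohexa-2,4-dien-1-yl 2-methylpropanoate (C1=C2 silyl enol ether), via lithium dienolate 17 (not isolated)
Conditions: Me3SiCl, then LiN(i-Pr)2 (internal quench), THF, −78 °C; non-aqueous work-up, used crude
Reagents that add atoms: chlorotrimethylsilane, C[Si](C)(C)Cl
Why: Kinetic α′-deprotonation of the enone at C1 is faster than enolisation of the hindered isobutyrate or γ-deprotonation at C5, and the chlorosilane already present traps the cross-conjugated enolate on oxygen at once.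

Step 11
Reactants: 18 (1R,6R)-3-{[(tert-butyldimethylsilyl)oxy]methyl}-6-isopropyl-4-[(trimethylsilyl)oxy]cyclohexa-2,4-dien-1-yl 2-methylpropanoate
Product: 20 (1S,5R,6R)-3-{[(tert-butyldimethylsilyl)oxy]methyl}-5-hydroxy-6-isopropyl-4-oxocyclohex-2-en-1-yl 2-methylpropanoate (C1–OH anti to isopropyl), via silyloxy epoxide 19 (not isolated)
Conditions: dimethyldioxirane (1.05 equiv), acetone/CH2Cl2, −78 → −30 °C; then 10% aq. citric acid, THF, 0 °C
Reagents that add atoms: dimethyldioxirane, CC1(C)OO1
Why: Rubottom oxidation, in which the electron-rich C1=C2 enol ether is epoxidised on the face opposite the C6 isopropyl and C5 acyloxy groups (both on the lower face), so that acidic opening should give the C1 carbinol trans to isopropyl and restore the enone.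

Step 12
Reactants: 21 (tert-butyldimethylsilyloxy)acetaldehyde; 22 ethyl 2-(triphenylphosphoranylidene)propanoate
Product: 23 ethyl (E)-4-[(tert-butyldimethylsilyl)oxy]-2-methylbut-2-enoate
Conditions: CH2Cl2, rt
Reagents that add atoms: none
Why: Wittig olefination with a stabilised ylide, which should give the (E)-trisubstituted enoate with the ester trans to the silyloxymethyl group.

Step 13
Reactants: 23 ethyl (E)-4-[(tert-butyldimethylsilyl)oxy]-2-methylbut-2-enoate
Product: 24 (E)-4-[(tert-butyldimethylsilyl)oxy]-2-methylbut-2-enoic acid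
Conditions: LiOH, THF/MeOH/H2O, rt; then dilute HCl to pH 4, 0 °C
Reagents that add atoms: lithium hydroxide, [Li+].[OH-]
Why: Saponification of the ethyl ester, under which the primary silyl ether and the alkene geometry are stable.

Step 14
Reactants: 24 (E)-4-[(tert-butyldimethylsilyl)oxy]-2-methylbut-2-enoic acid; 20 (1S,5R,6R)-3-{[(tert-butyldimethylsilyl)oxy]methyl}-5-hydroxy-6-isopropyl-4-oxocyclohex-2-en-1-yl 2-methylpropanoate
Product: 26 (1R,5S,6S)-3-{[(tert-butyldimethylsilyl)oxy]methyl}-5-(isobutyryloxy)-6-isopropyl-2-oxocyclohex-3-en-1-yl (E)-4-[(tert-butyldimethylsilyl)oxy]-2-methylbut-2-enoate, via mixed anhydride 25 (not isolated)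
Conditions: 2,4,6-trichlorobenzoyl chloride, Et3N, toluene, rt; then 20, 4-(dimethylamino)pyridine, rt
Reagents that add atoms: none
Why: Yamaguchi esterification, whose mixed anhydride and acylpyridinium relay acylate hindered secondary alcohols with α-branched enoic acids; the C1–O bond is not broken, and the trans C1/C6 arrangement is the more stable one should C1 enolise.

Step 15
Reactants: 26 (1R,5S,6S)-3-{[(tert-butyldimethylsilyl)oxy]methyl}-5-(isobutyryloxy)-6-isopropyl-2-oxocyclohex-3-en-1-yl (E)-4-[(tert-butyldimethylsilyl)oxy]-2-methylbut-2-enoate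
Product: 27 (1R,5S,6S)-3-(hydroxymethyl)-5-(isobutyryloxy)-6-isopropyl-2-oxocyclohex-3-en-1-yl (E)-4-hydroxy-2-methylbut-2-enoate (CNP0254776.1)
Conditions: HF·pyridine, pyridine/THF, 0 °C → rt
Reagents that add atoms: none
Why: Buffered fluoride cleavage of the two primary allylic silyl ethers under non-basic conditions, which should spare both esters and the α-acyloxy enone and avoid acyl migration.

**Compound list**
1 | 3-methylbutanal | CC(C)CC=O | starting material
2 | methyl vinyl ketone | CC(=O)C=C | starting material
3 | (S)-2-isopropyl-5-oxohexanal | O=C[C@@H](CCC(C)=O)C(C)C | intermediate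
4 | (4S)-3-hydroxy-4-isopropylcyclohexan-1-one, both C3 epimers (aldol, not isolated) | C1CC(=O)CC(O)[C@@H]1C(C)C | intermediate
5 | (S)-4-isopropylcyclohex-2-en-1-one | C1CC(=O)C=C[C@@H]1C(C)C | intermediate
6 | lithium (S)-4-isopropylcyclohexa-1,5-dien-1-olate (not isolated) | C1C=C([O-])C=C[C@@H]1C(C)C.[Li+] | intermediate
7 | (S)-4-isopropylcyclohexa-1,5-dien-1-yl trifluoromethanesulfonate | C1C=C(OS(=O)(=O)C(F)(F)F)C=C[C@@H]1C(C)C | intermediate
8 | methyl (S)-4-isopropylcyclohexa-1,5-diene-1-carboxylate | C1C=C(C(=O)OC)C=C[C@@H]1C(C)C | intermediate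
9 | [(S)-4-isopropylcyclohexa-1,5-dien-1-yl]methanol | C1C=C(CO)C=C[C@@H]1C(C)C | intermediate
10 | tert-butyl{[(S)-4-isopropylcyclohexa-1,5-dien-1-yl]methoxy}dimethylsilane | C1C=C(CO[Si](C)(C)C(C)(C)C)C=C[C@@H]1C(C)C | intermediate
11 | dioxygen (reacting as dye-sensitised singlet oxygen) | O=O | starting material
12 | tert-butyl{[(1S,4R,7S)-7-isopropyl-2,3-dioxabicyclo[2.2.2]oct-5-en-5-yl]methoxy}dimethylsilane, anti endoperoxide | C1[C@H]2OO[C@H](C=C2CO[Si](C)(C)C(C)(C)C)[C@@H]1C(C)C | intermediate
13 | (4S,5S)-2-{[(tert-butyldimethylsilyl)oxy]methyl}-4-hydroxy-5-isopropylcyclohex-2-en-1-one | C1C(=O)C(CO[Si](C)(C)C(C)(C)C)=C[C@@H](O)[C@@H]1C(C)C | intermediate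
14 | isobutyric acid | CC(C)C(=O)O | starting material
15 | alkoxyphosphonium isobutyrate of 13 at C5–O (not isolated) | C1C(=O)C(CO[Si](C)(C)C(C)(C)C)=C[C@@H](O[P+](c2ccccc2)(c2ccccc2)c2ccccc2)[C@@H]1C(C)C.CC(C)C(=O)[O-] | intermediate
16 | (1R,6S)-3-{[(tert-butyldimethylsilyl)oxy]methyl}-6-isopropyl-4-oxocyclohex-2-en-1-yl 2-methylpropanoate | C1C(=O)C(CO[Si](C)(C)C(C)(C)C)=C[C@H](OC(=O)C(C)C)[C@@H]1C(C)C | intermediate
17 | lithium C1=C2 dienolate of 16 (not isolated) | C1=C([O-])C(CO[Si](C)(C)C(C)(C)C)=C[C@H](OC(=O)C(C)C)[C@@H]1C(C)C.[Li+] | intermediate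
18 | (1R,6R)-3-{[(tert-butyldimethylsilyl)oxy]methyl}-6-isopropyl-4-[(trimethylsilyl)oxy]cyclohexa-2,4-dien-1-yl 2-methylpropanoate | C1=C(O[Si](C)(C)C)C(CO[Si](C)(C)C(C)(C)C)=C[C@H](OC(=O)C(C)C)[C@@H]1C(C)C | intermediate
19 | C1–C2 epoxide of 18 on the face anti to isopropyl, trimethylsilyloxy on C2 (not isolated) | C[Si](C)(C)O[C@@]12O[C@@H]1[C@@H](C(C)C)[C@@H](OC(=O)C(C)C)C=C2CO[Si](C)(C)C(C)(C)C | intermediate
20 | (1S,5R,6R)-3-{[(tert-butyldimethylsilyl)oxy]methyl}-5-hydroxy-6-isopropyl-4-oxocyclohex-2-en-1-yl 2-methylpropanoate | O[C@H]1C(=O)C(CO[Si](C)(C)C(C)(C)C)=C[C@H](OC(=O)C(C)C)[C@@H]1C(C)C | intermediate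
21 | (tert-butyldimethylsilyloxy)acetaldehyde | O=CCO[Si](C)(C)C(C)(C)C | starting material
22 | ethyl 2-(triphenylphosphoranylidene)propanoate | CCOC(=O)C(C)=P(c1ccccc1)(c1ccccc1)c1ccccc1 | starting material
23 | ethyl (E)-4-[(tert-butyldimethylsilyl)oxy]-2-methylbut-2-enoate | CCOC(=O)/C(C)=C/CO[Si](C)(C)C(C)(C)C | intermediate
24 | (E)-4-[(tert-butyldimethylsilyl)oxy]-2-methylbut-2-enoic acid | C/C(=C\CO[Si](C)(C)C(C)(C)C)C(=O)O | intermediate
25 | mixed anhydride of 24 with 2,4,6-trichlorobenzoic acid (not isolated) | C/C(=C\CO[Si](C)(C)C(C)(C)C)C(=O)OC(=O)c1c(Cl)cc(Cl)cc1Cl | intermediate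
26 | (1R,5S,6S)-3-{[(tert-butyldimethylsilyl)oxy]methyl}-5-(isobutyryloxy)-6-isopropyl-2-oxocyclohex-3-en-1-yl (E)-4-[(tert-butyldimethylsilyl)oxy]-2-methylbut-2-enoate | C/C(=C\CO[Si](C)(C)C(C)(C)C)C(=O)O[C@H]1C(=O)C(CO[Si](C)(C)C(C)(C)C)=C[C@H](OC(=O)C(C)C)[C@@H]1C(C)C | intermediate
27 | (1R,5S,6S)-3-(hydroxymethyl)-5-(isobutyryloxy)-6-isopropyl-2-oxocyclohex-3-en-1-yl (E)-4-hydroxy-2-methylbut-2-enoate | C/C(=C\CO)C(=O)O[C@H]1C(=O)C(CO)=C[C@H](OC(=O)C(C)C)[C@@H]1C(C)C | target

**Totals**
Total step count: 15. Longest linear sequence: 13 steps (steps 1–11, 14 and 15).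

**Steps most likely to fail**

Step 8. The amine may remove the C5 bridgehead hydrogen instead of C2–H, so that the ketone ends up at C5 and the carbinol at C2. The fallback sets out from 12 and comes back at 16, fixing the regiochemistry by ring size instead of by proton choice. Reduction of the O–O bond of 12 with Zn and acetic acid should give the cis-enediol F1 (C2–OH and C5–OH both anti to isopropyl). Bu4NF then frees C7–OH to give the triol F2. 2,2-Dimethoxypropane with pyridinium p-toluenesulfonate can only close a six-membered acetal across O2 and O7, giving the acetonide F3 with C5–OH as the one free hydroxyl. Mitsunobu esterification of F3 with isobutyric acid inverts C5 to the acetonide isobutyrate F4. Aqueous acetic acid removes the acetal to give the diol F5, TBSCl and imidazole silylate only the primary C7–OH to give the allylic alcohol F6, and MnO2 oxidises the remaining C2 carbinol to the enone 16.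

Step 9. The weakly acidic aliphatic acid may activate and displace slowly at the hindered C5 carbinol, so that hydrazide alkylation or elimination followed by aromatisation to the phenol takes over. The fallback sets out from 13 and comes back at 16. The alcohol is converted with methanesulfonyl chloride and Et3N at −20 °C into the mesylate F7, which is displaced with inversion by cesium isobutyrate and 18-crown-6 in toluene. This carboxylate SN2 reaction has no acidity requirement for the nucleophile.

Step 7. The oxygen may show poor facial discrimination, so that the syn adduct dominates, alongside some ene hydroperoxidation and aromatisation of the diene. The fallback sets out from 10 and comes back at 16 and uses the other diastereomer instead of discarding it. The syn endoperoxide F8 is rearranged with Et3N to the cis hydroxy enone F9 (C5–OH syn to isopropyl), which is acylated with retention by isobutyryl chloride, pyridine and catalytic 4-(dimethylamino)pyridine to give 16. Both faces of the cycloaddition therefore lead to the same intermediate.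

**Further compounds**
F1 | step 8 | (2R,5S,6S)-3-{[(tert-butyldimethylsilyl)oxy]methyl}-6-isopropylcyclohex-3-ene-2,5-diol (target numbering), cis-diol anti to isopropyl | C1[C@@H](O)C(CO[Si](C)(C)C(C)(C)C)=C[C@@H](O)[C@@H]1C(C)C
F2 | step 8 | 3-(hydroxymethyl)-6-isopropylcyclohex-3-ene-2,5-diol (target numbering), both ring hydroxyls anti to isopropyl | C1[C@@H](O)C(CO)=C[C@@H](O)[C@@H]1C(C)C
F3 | step 8 | O2,O7-isopropylidene acetal of F2 with free C5–OH anti to isopropyl | C1[C@H]2OC(C)(C)OCC2=C[C@@H](O)[C@@H]1C(C)C
F4 | step 8 | O2,O7-isopropylidene acetal carrying the C5 isobutyrate syn to isopropyl | C1[C@H]2OC(C)(C)OCC2=C[C@H](OC(=O)C(C)C)[C@@H]1C(C)C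
F5 | step 8 | C5 isobutyrate of the C2,C7-diol (C5–O syn, C2–OH anti to isopropyl) | C1[C@@H](O)C(CO)=C[C@H](OC(=O)C(C)C)[C@@H]1C(C)C
F6 | step 8 | C5 isobutyrate with C7–OTBS and free C2–OH | C1[C@@H](O)C(CO[Si](C)(C)C(C)(C)C)=C[C@H](OC(=O)C(C)C)[C@@H]1C(C)C
F7 | step 9 | C5 methanesulfonate of 13 | C1C(=O)C(CO[Si](C)(C)C(C)(C)C)=C[C@@H](OS(C)(=O)=O)[C@@H]1C(C)C
F8 | step 7 | syn endoperoxide, C2/C5 epimer of 12 with the peroxide bridge on the isopropyl face | C1[C@@H]2OO[C@@H](C=C2CO[Si](C)(C)C(C)(C)C)[C@@H]1C(C)C
F9 | step 7 | cis hydroxy enone, C5 epimer of 13 (C5–OH syn to isopropyl) | C1C(=O)C(CO[Si](C)(C)C(C)(C)C)=C[C@H](O)[C@@H]1C(C)C
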